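A direct plan would make 5,7-di-O-benzylkaempferol A2 by an Algar–Flynn–Oyamada reaction of chalcone A1, oxidise it with PhI(OAc)2 in methanol to the 2,3-dimethoxy-3-hydroxyflavanone A3, ionise this to the para-quinone methide 3,4-dione A4, and let kaempferol 3,5,4'-triacetate A5 add by C-8 and O-7 under a chiral phosphoric acid to give the protected core A6, followed by removal of acetates and benzyl ethers.
Weakest step 1, the union of A4 with A5: a single intermolecular step would have to deliver C-8 over C-6 attack, C- over O-arylation, cross- over self-coupling and the absolute configuration of a quaternary carbon, with a triply acetylated, electron-poor arene as nucleophile and an unstable tricarbonyl methide as electrophile.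
Weakest step 2, the oxidation of A2 to A3: it would be run beside a free para-substituted phenol, the preferred substrate of PhI(OAc)2, so dearomatisation of ring B competes with oxidation of the flavonol.
Weakest step 3, the Algar–Flynn–Oyamada closure of A1: a 6'-alkoxy-2'-hydroxychalcone is the case that tends to divert to the aurone.

**Retrosynthetic overview**
- Key disconnection: the C-2–O-1 bond of chromanone ring C together with the C-3–OH bond. Read backwards, the dihydrofuran (O-7 and C-8 of the flavonol unit, C-3 and C-2 of the chromanone unit) is a 2-aroyl-3-arylbenzofuran plus one oxygen, that is, a 2'-hydroxychalcone whose enone double bond is locked in a furan. This gives the flat, achiral precursor 13.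
- Forward, one asymmetric oxygen transfer to that furan C=C and anti 6-endo capture by the ring A phenol would close ring C last and set the quaternary C-2 and the hemiketal C-3 together.
- The furan is closed before ring C by a Rap–Stoermer condensation (O-7–C-3 and C-2–C-3 bonds) of bromoketone 10 with 8-aroylflavonol 6. The C-2–C-8 bond comes from a carbonylative Suzuki coupling at the C-8 iodide of perbenzylated kaempferol, so C-2 is carbon monoxide.
- Ring order: flavonol (bought as kaempferol), then furan, then chromanone ring C. There is no oxidised flavonol, no Algar–Flynn–Oyamada step and no intermolecular stereodefining C–C bond; regiochemistry (iodination), C–C bond formation (palladium) and stereochemistry (intramolecular, one face selection on a flat arene) are settled in separate steps.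

Key step: step 8

Assumption: the enantiomer of the salen manganese catalyst is taken to be the one that delivers oxygen to the furan face that leads to (2R,3S). Locants C-2, C-3, C-4, O-1 and ring A refer to the chromanone unit; positions of the flavonol unit are written out.

**Step 1**
Reactants: 1 kaempferol
Product: 2 3,5,7-tris(benzyloxy)-2-[4-(benzyloxy)phenyl]-4H-chromen-4-one (tetra-O-benzylkaempferol)
Conditions: BnBr (6 equiv), K2CO3, Bu4NI (cat.), DMF, 80 °C
Reagents that add atoms: benzyl bromide, BrCc1ccccc1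
Why: exhaustive Williamson etherification, in which excess halide and heat should also alkylate the chelated 5-OH.

**Step 2**
Reactants: 2 tetra-O-benzylkaempferol
Product: 3 3,5,7-tris(benzyloxy)-2-[4-(benzyloxy)phenyl]-8-iodo-4H-chromen-4-one
Conditions: N-iodosuccinimide (1.1 equiv), CF3CO2H (cat.), MeCN–CH2Cl2, 0 °C to rt, dark
Reagents that add atoms: N-iodosuccinimide, O=C1CCC(=O)N1I
Why: electrophilic aromatic iodination, which on 5,7-di-O-alkylflavones should enter C-8 (between O-7 and the ring oxygen) because C-6 lies between two benzyloxy groups and ring B is deactivated by the pyranone.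

**Step 3**
Reactants: 3 8-iodide; 4 [4-(benzyloxy)phenyl]boronic acid
Product: 5 3,5,7-tris(benzyloxy)-8-[4-(benzyloxy)benzoyl]-2-[4-(benzyloxy)phenyl]-4H-chromen-4-one
Conditions: CO (1 atm), PdCl2(PPh3)2 (5 mol %), K2CO3, anisole, 80 °C
Reagents that add atoms: carbon monoxide, [C-]#[O+]
Why: carbonylative Suzuki–Miyaura coupling, in which zerovalent palladium inserts into the C-8 iodide, CO insertion (favoured for an electron-rich, doubly ortho-substituted aryl) precedes transmetalation, and the new carbonyl carbon becomes C-2 of the chromanone unit.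

**Step 4**
Reactants: 5 8-aroyl tetrabenzyl ether
Product: 6 3-(benzyloxy)-8-[4-(benzyloxy)benzoyl]-2-[4-(benzyloxy)phenyl]-5,7-dihydroxy-4H-chromen-4-one
Conditions: BCl3 (2.5 equiv), CH2Cl2, −78 °C; then MeOH
Reagents that add atoms: none
Why: chelation-controlled ether cleavage by a boron Lewis acid, which should remove only the benzyl groups that sit in a six-membered chelate with a carbonyl (O-5 with the pyranone C=O, O-7 with the new 8-aroyl C=O), leaving the 3-O-benzyl (five-membered chelate) and the para benzyl ethers.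

**Step 5**
Reactants: 7 1-[2,4-bis(benzyloxy)-6-hydroxyphenyl]ethan-1-one
Product: 8 1-[2,4-bis(benzyloxy)-6-(methoxymethoxy)phenyl]ethan-1-one
Conditions: MOMCl, iPr2NEt, CH2Cl2, 0 to 40 °C
Reagents that add atoms: chloromethyl methyl ether, COCCl
Why: Williamson-type O-alkylation (MOM protection) of the chelated phenol, which masks the oxygen that would otherwise displace bromide intramolecularly to a coumaranone and which acid later unveils without touching benzyl ethers.

**Step 6**
Reactants: 8 MOM-protected acetophenone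
Product: 10 1-[2,4-bis(benzyloxy)-6-(methoxymethoxy)phenyl]-2-bromoethan-1-one, via trimethylsilyl enol ether 9 (not isolated)
Conditions: LiN(SiMe3)2, Me3SiCl, THF, −78 °C; then N-bromosuccinimide, THF, −78 to 0 °C
Reagents that add atoms: N-bromosuccinimide, O=C1CCC(=O)N1Br
Why: α-bromination of a ketone through its silyl enol ether (only the methyl group is enolisable), which avoids HBr and ring bromination of the electron-rich arene.

**Step 7**
Reactants: 6 8-aroyl-5,7-dihydroxyflavonol dibenzyl ether; 10 α-bromoketone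
Product: 13 8-[2,4-bis(benzyloxy)-6-hydroxybenzoyl]-3-(benzyloxy)-2,9-bis[4-(benzyloxy)phenyl]-5-hydroxy-4H-furo[2,3-h]chromen-4-one, via 7-O-phenacyl ether 11 (not isolated), via MOM-protected furochromenone 12 (not isolated)
Conditions: K2CO3, DMF, rt to 90 °C; then HCl (3 M aq.), MeOH–THF, 50 °C
Reagents that add atoms: none
Why: Rap–Stoermer benzofuran synthesis, in which the 7-OH (the more acidic of the two chelated phenols) is alkylated, the α-aryloxy ketone enolate of 11 adds 5-exo-trig to the neighbouring diaryl ketone and water is lost to the aromatic furan, after which acid removes only the MOM acetal.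

**Step 8**
Reactants: 13 2-aroyl-3-arylfuro[2,3-h]flavone
Product: 15 (2R,3S)-5,7-bis(benzyloxy)-2-[4-(benzyloxy)phenyl]-3-hydroxychroman-4-one joined by C-2 to C-8 and by C-3 to O-7 of 3,4'-di-O-benzylkaempferol (cis-fused dihydrofuran hemiketal), via furan epoxide 14 (not isolated)
Conditions: [N,N'-bis(3,5-di-tert-butylsalicylidene)-trans-cyclohexane-1,2-diaminato]MnCl (10 mol %; the enantiomer that gives (2R,3S)-15), N-methylmorpholine N-oxide (5 equiv), mCPBA (1.5 equiv), CH2Cl2, −78 to −40 °C
Reagents that add atoms: m-chloroperoxybenzoic acid, O=C(OO)c1cccc(Cl)c1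
Why: Proposed new method: the oxomanganese salen species (pentavalent manganese, formed from the trivalent precatalyst and mCPBA) should transfer oxygen to the furan C=C of 13, bonding first at the acyl-bearing carbon (future C-3) so that charge builds up on the doubly benzylic carbon (future C-2), and the chelated 2-hydroxyl of the aroyl group then opens epoxide 14 at that carbon anti to the new C–O bond, as the phenoxide does on a chalcone epoxide in the Algar–Flynn–Oyamada reaction. The closest known reaction types are the salen-manganese (Jacobsen–Katsuki) epoxidation of isoflavones, chromenes and tetrasubstituted indenes, the dioxirane epoxidation of benzofurans and flavones, and the 6-endo opening of 2'-hydroxychalcone epoxides; new is their combination as an enantioselective dearomatising oxidative cyclisation of a 2-aroylbenzofuran. Chromanone ring C closes 6-endo-tet at the benzylic epoxide carbon (6-exo-trig onto the methide carbon if 14 first opens to its zwitterion), while the furan ring is kept and only dearomatised. C-3 is set by the catalyst through the face of oxygen transfer and C-2 follows from it by inversion, because the new six-membered ring can only be cis-fused to the five-membered one, so the 3-OH ends up cis to the aryl group at C-2 as in the target. The step needs oxidation of the furan double bond before the 3-benzyloxyflavone double bond and the arenes (the furan carbon is benzylic to two oxygen-rich arenes, the flavone double bond is a tetrasubstituted vinylogous ester and both free phenols are chelated), 6-endo over 5-exo attack at the acetal carbon (which the benzylic stabilisation at C-2 should secure), and capture faster than collapse of 14 to the achiral ortho-quinone methide dione (which the phenol held four atoms from C-2 should ensure).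

**Step 9**
Reactants: 15 penta-O-benzyl cyclisation product
Product: 16 target, (2R,3S)-3,5,7-trihydroxy-2-(4-hydroxyphenyl)chroman-4-one joined by C-2 to C-8 and by C-3 to O-7 of kaempferol
Conditions: H2 (1 atm), Pd/C (10% palladium on carbon), THF–MeOH, rt
Reagents that add atoms: none
Why: catalytic hydrogenolysis of five primary aryl benzyl ethers, which should be faster than cleavage of the tertiary, shielded C-2–O-1 ether or reduction of the flavonol double bond, under neutral conditions that leave the hemiketal and both stereocentres untouched.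

**Compound list**

1 | kaempferol | O=c1c(O)c(-c2ccc(O)cc2)oc2cc(O)cc(O)c12 | starting material
2 | 3,5,7-tris(benzyloxy)-2-[4-(benzyloxy)phenyl]-4H-chromen-4-one | O=c1c(OCc2ccccc2)c(-c2ccc(OCc3ccccc3)cc2)oc2cc(OCc3ccccc3)cc(OCc3ccccc3)c12 | intermediate
3 | 3,5,7-tris(benzyloxy)-2-[4-(benzyloxy)phenyl]-8-iodo-4H-chromen-4-one | O=c1c(OCc2ccccc2)c(-c2ccc(OCc3ccccc3)cc2)oc2c(I)c(OCc3ccccc3)cc(OCc3ccccc3)c12 | intermediate
4 | [4-(benzyloxy)phenyl]boronic acid | OB(O)c1ccc(OCc2ccccc2)cc1 | starting material
5 | 3,5,7-tris(benzyloxy)-8-[4-(benzyloxy)benzoyl]-2-[4-(benzyloxy)phenyl]-4H-chromen-4-one | O=c1c(OCc2ccccc2)c(-c2ccc(OCc3ccccc3)cc2)oc2c(C(=O)c3ccc(OCc4ccccc4)cc3)c(OCc3ccccc3)cc(OCc3ccccc3)c12 | intermediate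
6 | 3-(benzyloxy)-8-[4-(benzyloxy)benzoyl]-2-[4-(benzyloxy)phenyl]-5,7-dihydroxy-4H-chromen-4-one | O=c1c(OCc2ccccc2)c(-c2ccc(OCc3ccccc3)cc2)oc2c(C(=O)c3ccc(OCc4ccccc4)cc3)c(O)cc(O)c12 | intermediate
7 | 1-[2,4-bis(benzyloxy)-6-hydroxyphenyl]ethan-1-one | CC(=O)c1c(O)cc(OCc2ccccc2)cc1OCc1ccccc1 | starting material
8 | 1-[2,4-bis(benzyloxy)-6-(methoxymethoxy)phenyl]ethan-1-one | CC(=O)c1c(OCOC)cc(OCc2ccccc2)cc1OCc1ccccc1 | intermediate
9 | ({1-[2,4-bis(benzyloxy)-6-(methoxymethoxy)phenyl]ethenyl}oxy)trimethylsilane | C=C(O[Si](C)(C)C)c1c(OCOC)cc(OCc2ccccc2)cc1OCc1ccccc1 | intermediate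
10 | 1-[2,4-bis(benzyloxy)-6-(methoxymethoxy)phenyl]-2-bromoethan-1-one | O=C(CBr)c1c(OCOC)cc(OCc2ccccc2)cc1OCc1ccccc1 | intermediate
11 | 3-(benzyloxy)-8-[4-(benzyloxy)benzoyl]-2-[4-(benzyloxy)phenyl]-7-{2-[2,4-bis(benzyloxy)-6-(methoxymethoxy)phenyl]-2-oxoethoxy}-5-hydroxy-4H-chromen-4-one | O=c1c(OCc2ccccc2)c(-c2ccc(OCc3ccccc3)cc2)oc2c(C(=O)c3ccc(OCc4ccccc4)cc3)c(OCC(=O)c3c(OCOC)cc(OCc4ccccc4)cc3OCc3ccccc3)cc(O)c12 | intermediate
12 | 8-[2,4-bis(benzyloxy)-6-(methoxymethoxy)benzoyl]-3-(benzyloxy)-2,9-bis[4-(benzyloxy)phenyl]-5-hydroxy-4H-furo[2,3-h]chromen-4-one | O=C(c1c(OCOC)cc(OCc2ccccc2)cc1OCc1ccccc1)c1oc2cc(O)c3c(=O)c(OCc4ccccc4)c(-c4ccc(OCc5ccccc5)cc4)oc3c2c1-c1ccc(OCc2ccccc2)cc1 | intermediate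
13 | 8-[2,4-bis(benzyloxy)-6-hydroxybenzoyl]-3-(benzyloxy)-2,9-bis[4-(benzyloxy)phenyl]-5-hydroxy-4H-furo[2,3-h]chromen-4-one | O=C(c1c(O)cc(OCc2ccccc2)cc1OCc1ccccc1)c1oc2cc(O)c3c(=O)c(OCc4ccccc4)c(-c4ccc(OCc5ccccc5)cc4)oc3c2c1-c1ccc(OCc2ccccc2)cc1 | intermediate
14 | 8,9-epoxide of 13 (8,9-epoxy-8,9-dihydrofurochromenone; oxygen on the face that becomes the 3-OH face) | O=C(c1c(O)cc(OCc2ccccc2)cc1OCc1ccccc1)[C@]12O[C@@]1(c1ccc(OCc3ccccc3)cc1)c1c(cc(O)c3c(=O)c(OCc4ccccc4)c(-c4ccc(OCc5ccccc5)cc4)oc13)O2 | intermediate
15 | (2R,3S) cis-fused cyclisation product; chromanone unit 5,7-di-O-benzyl and 4'-O-benzyl, 3-OH free; flavonol unit 3,4'-di-O-benzyl, 5-OH free | O=C1c2c(OCc3ccccc3)cc(OCc3ccccc3)cc2O[C@]2(c3ccc(OCc4ccccc4)cc3)c3c(cc(O)c4c(=O)c(OCc5ccccc5)c(-c5ccc(OCc6ccccc6)cc5)oc34)O[C@]12O | intermediate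
16 | target (CNP0314633.1), (2R,3S) | O=C1c2c(O)cc(O)cc2O[C@]2(c3ccc(O)cc3)c3c(cc(O)c4c(=O)c(O)c(-c5ccc(O)cc5)oc34)O[C@]12O | target

**Step count and risks**

Total: 9 steps. Longest linear sequence: 7 steps (steps 1, 2, 3, 4, 7, 8, 9).

Steps most likely to fail:

1. Step 8 (Proposed new method). Oxygen transfer may show poor facial selectivity, the epoxide may leak through the achiral ortho-quinone methide dione before capture, or the flavone double bond or the phenols may be oxidised in competition. Fallback: set out from 13 and use dimethyldioxirane in acetone–CH2Cl2 at −40 to 0 °C, the known dioxirane epoxidation of benzofurans. This should give the racemic epoxide, that is 14 together with the mirror-image epoxide F1, which would close in the same way to 15 and its (2S,3R) enantiomer F2. Separation by preparative HPLC on a chiral stationary phase (amylose tris(3,5-dimethylphenylcarbamate)) returns to the route at 15.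

2. Step 3. At the doubly ortho-substituted iodide, direct biaryl coupling or reduction of the C–I bond may outrun CO insertion and transmetalation. Fallback: set out from 3; iodine–magnesium exchange (iPrMgCl·LiCl, THF, −40 °C) should give the 8-magnesiated flavone F3, addition to 4-(benzyloxy)benzaldehyde the racemic diarylcarbinol F4, and oxidation (MnO2, CH2Cl2) returns to the route at 5.

3. Step 9. Hydrogenolysis may also cleave the doubly benzylic C-2–O-1 bond or reduce the hemiketal and ketone, or stall on the polyphenol. Fallback: set out from 15 and debenzylate without reduction, with BCl3 and pentamethylbenzene as cation scavenger in CH2Cl2 at −78 °C, which returns to the route at 16; no new compound is made (F0).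

**Further compounds**

F1 | step 8 | mirror-image epoxide (enantiomer of 14) | O=C(c1c(O)cc(OCc2ccccc2)cc1OCc1ccccc1)[C@@]12O[C@]1(c1ccc(OCc3ccccc3)cc1)c1c(cc(O)c3c(=O)c(OCc4ccccc4)c(-c4ccc(OCc5ccccc5)cc4)oc13)O2
F2 | step 8 | (2S,3R) enantiomer of 15 | O=C1c2c(OCc3ccccc3)cc(OCc3ccccc3)cc2O[C@@]2(c3ccc(OCc4ccccc4)cc3)c3c(cc(O)c4c(=O)c(OCc5ccccc5)c(-c5ccc(OCc6ccccc6)cc5)oc34)O[C@@]12O
F3 | step 3 | 3,5,7-tris(benzyloxy)-2-[4-(benzyloxy)phenyl]-8-(chloromagnesio)-4H-chromen-4-one | O=c1c(OCc2ccccc2)c(-c2ccc(OCc3ccccc3)cc2)oc2c([Mg]Cl)c(OCc3ccccc3)cc(OCc3ccccc3)c12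
F4 | step 3 | racemic 3,5,7-tris(benzyloxy)-8-{[4-(benzyloxy)phenyl](hydroxy)methyl}-2-[4-(benzyloxy)phenyl]-4H-chromen-4-one | O=c1c(OCc2ccccc2)c(-c2ccc(OCc3ccccc3)cc2)oc2c(C(O)c3ccc(OCc4ccccc4)cc3)c(OCc3ccccc3)cc(OCc3ccccc3)c12
F0 | step 9 | none | none
A1 | direct plan | (E)-1-[2,4-bis(benzyloxy)-6-hydroxyphenyl]-3-[4-(tetrahydro-2H-pyran-2-yloxy)phenyl]prop-2-en-1-one | O=C(/C=C/c1ccc(OC2CCCCO2)cc1)c1c(O)cc(OCc2ccccc2)cc1OCc1ccccc1
A2 | direct plan | 5,7-bis(benzyloxy)-3-hydroxy-2-(4-hydroxyphenyl)-4H-chromen-4-one | O=c1c(O)c(-c2ccc(O)cc2)oc2cc(OCc3ccccc3)cc(OCc3ccccc3)c12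
A3 | direct plan | 5,7-bis(benzyloxy)-3-hydroxy-2-(4-hydroxyphenyl)-2,3-dimethoxychroman-4-one (diastereomer mixture) | COC1(c2ccc(O)cc2)Oc2cc(OCc3ccccc3)cc(OCc3ccccc3)c2C(=O)C1(O)OC
A4 | direct plan | 5,7-bis(benzyloxy)-2-(4-oxocyclohexa-2,5-dien-1-ylidene)chromane-3,4-dione | O=C1C=CC(=C2Oc3cc(OCc4ccccc4)cc(OCc4ccccc4)c3C(=O)C2=O)C=C1
A5 | direct plan | kaempferol 3,5,4'-triacetate | CC(=O)Oc1ccc(-c2oc3cc(O)cc(OC(C)=O)c3c(=O)c2OC(C)=O)cc1
A6 | direct plan | (2R,3S) cis-fused annulation product, chromanone unit 5,7-di-O-benzyl, flavonol unit 3,5,4'-tri-O-acetyl | O=C1c2c(OCc3ccccc3)cc(OCc3ccccc3)cc2O[C@]2(c3ccc(O)cc3)c3c(cc(OC(C)=O)c4c(=O)c(OC(C)=O)c(-c5ccc(OC(C)=O)cc5)oc34)O[C@]12O
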